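**Retrosynthetic overview**
1. Target 18 ← O-methylation of tertiary ortho-quinol 17 ← 1,2-allylation of the C5 carbonyl of ortho-quinone 16 ← catechol 15.
2. Catechol 15 ← trans-dihydrobenzofuran 14, whose O1–C7a bond comes from intramolecular aryl C–O coupling of bromo alcohol 13 with retention at C2.
3. 13 ← Evans syn-aldol adduct 10: the C2–C3 bond joins the ring-A arylacetyl imide 7 and 3,4,5-trimethoxybenzaldehyde 8; the imide carbon is reduced to the C3 methyl.
4. Ring order: aromatic rings A and C are bought; the dihydrofuran ring is closed in step 10; ring A is dearomatised last (step 12).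

Assumption: the two C5 epimers formed in step 12 are diastereomers and are taken to be separable on silica; 1, 6 and 8 are bought.

**Step 1**
Reactants: 1 3,4-dihydroxyphenylacetic acid
Product: 2 benzyl [3,4-bis(benzyloxy)phenyl]acetate
Conditions: BnBr (3.5 equiv), K2CO3, DMF, 60 °C
Reagents that add atoms: benzyl bromide, BrCc1ccccc1
Why: Williamson-type SN2 O-alkylation of both phenoxides and the carboxylate gives the fully benzylated compound in one operation.

**Step 2**
Reactants: 2 benzyl [3,4-bis(benzyloxy)phenyl]acetate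
Product: 3 [3,4-bis(benzyloxy)phenyl]acetic acid
Conditions: NaOH, THF/MeOH/H2O, 50 °C; then 1 M HCl
Reagents that add atoms: sodium hydroxide, [Na+].[OH-]
Why: Ester saponification cleaves only the benzyl ester, since aryl benzyl ethers are inert to hydroxide.

**Step 3**
Reactants: 3 [3,4-bis(benzyloxy)phenyl]acetic acid
Product: 4 [4,5-bis(benzyloxy)-2-bromophenyl]acetic acid
Conditions: NBS (1.05 equiv), MeCN, 0 °C → rt, dark
Reagents that add atoms: N-bromosuccinimide, O=C1CCC(=O)N1Br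
Why: Electrophilic aromatic bromination goes para to the 3-benzyloxy group and ortho to the side chain, the usual outcome for 3,4-dialkoxyphenylacetic acids, and places the halogen where ring oxygen O1 will later be attached.

**Step 4**
Reactants: 4 [4,5-bis(benzyloxy)-2-bromophenyl]acetic acid
Product: 5 [4,5-bis(benzyloxy)-2-bromophenyl]acetyl chloride
Conditions: (COCl)2, cat. DMF, CH2Cl2, 0 °C → rt; concentrate
Reagents that add atoms: oxalyl chloride, O=C(Cl)C(Cl)=O
Why: Vilsmeier-type activation converts the acid into the acid chloride under neutral conditions that leave benzyl ethers and the aryl bromide alone.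

**Step 5**
Reactants: 5 [4,5-bis(benzyloxy)-2-bromophenyl]acetyl chloride; 6 (S)-4-benzyl-1,3-oxazolidin-2-one
Product: 7 (S)-4-benzyl-3-{[4,5-bis(benzyloxy)-2-bromophenyl]acetyl}-1,3-oxazolidin-2-one
Conditions: 6, n-BuLi, THF, −78 °C; then 5, −78 → 0 °C
Reagents that add atoms: none
Why: N-acylation of the lithiated Evans auxiliary by the acid chloride is fast at −78 °C and installs the chiral controller.

**Step 6**
Reactants: 7 (S)-4-benzyl-3-{[4,5-bis(benzyloxy)-2-bromophenyl]acetyl}-1,3-oxazolidin-2-one; 8 3,4,5-trimethoxybenzaldehyde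
Product: 10 (4S)-4-benzyl-3-[(2S,3S)-2-[4,5-bis(benzyloxy)-2-bromophenyl]-3-hydroxy-3-(3,4,5-trimethoxyphenyl)propanoyl]-1,3-oxazolidin-2-one, via Z-dibutylboron enolate 9 (not isolated)
Conditions: Bu2BOTf, i-Pr2NEt, CH2Cl2, −78 → 0 °C; 8, −78 → 0 °C; pH 7 buffer, MeOH, 30% H2O2, 0 °C
Reagents that add atoms: none
Why: In this Evans syn-aldol reaction the Z-boron enolate reacts through a closed Zimmerman–Traxler chair on the face away from the auxiliary benzyl group, which forms the fragment-joining C–C bond and sets the 2,3-syn (2S,3S) pair that becomes C3 and C2 of the target.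

**Step 7**
Reactants: 10 the aldol adduct
Product: 11 (1S,2R)-2-[4,5-bis(benzyloxy)-2-bromophenyl]-1-(3,4,5-trimethoxyphenyl)propane-1,3-diol
Conditions: LiBH4, MeOH (1 equiv), THF, 0 °C
Reagents that add atoms: none
Why: Reductive cleavage of the imide by borohydride releases the auxiliary and gives the primary alcohol without touching either stereocentre (the descriptor at C2 changes only through priority rules).

**Step 8**
Reactants: 11 the 1,3-diol
Product: 12 (2R,3S)-2-[4,5-bis(benzyloxy)-2-bromophenyl]-3-hydroxy-3-(3,4,5-trimethoxyphenyl)propyl 4-methylbenzenesulfonate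
Conditions: TsCl (1.1 equiv), pyridine, CH2Cl2, 0 °C
Reagents that add atoms: 4-toluenesulfonyl chloride, Cc1ccc(cc1)S(Cl)(=O)=O
Why: Sulfonylation is selective for the unhindered primary hydroxyl over the secondary benzylic one at 0 °C.

**Step 9**
Reactants: 12 the primary tosylate
Product: 13 (1S,2S)-2-[4,5-bis(benzyloxy)-2-bromophenyl]-1-(3,4,5-trimethoxyphenyl)propan-1-ol
Conditions: LiBHEt3, THF, 0 °C → rt
Reagents that add atoms: none
Why: SN2 hydride displacement of the primary tosylate gives the C3 methyl group, while the aryl bromide is inert to this hydride and no stereocentre is involved.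

**Step 10**
Reactants: 13 the bromo alcohol
Product: 14 (2S,3S)-5,6-bis(benzyloxy)-3-methyl-2-(3,4,5-trimethoxyphenyl)-2,3-dihydro-1-benzofuran
Conditions: CuI (copper iodide, 10 mol%), 3,4,7,8-tetramethyl-1,10-phenanthroline (20 mol%), Cs2CO3, toluene, 110 °C
Reagents that add atoms: none
Why: Intramolecular Ullmann-type aryl etherification closes the five-membered ring through the alkoxide oxygen, so the carbinol C–O bond is never broken and the (1S,2S) alcohol maps with retention onto the trans-(2S,3S) dihydrobenzofuran.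

**Step 11**
Reactants: 14 the bis-benzyl ether
Product: 15 (2S,3S)-3-methyl-2-(3,4,5-trimethoxyphenyl)-2,3-dihydro-1-benzofuran-5,6-diol
Conditions: H2 (1 atm), 10% Pd/C, EtOAc/MeOH, rt; filter under argon, use at once
Reagents that add atoms: none
Why: Catalytic hydrogenolysis removes the two primary benzyl ethers much faster than it attacks the hindered cyclic secondary benzylic ether, freeing the air-sensitive catechol.

**Step 12**
Reactants: 15 the catechol
Product: 17 (2S,3S,5R)-5-allyl-5-hydroxy-3-methyl-2-(3,4,5-trimethoxyphenyl)-2,3-dihydro-1-benzofuran-6(5H)-one, via ortho-quinone 16 (not isolated)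
Conditions: NaIO4 on SiO2, CH2Cl2, 0 °C, filter; add to (allyl)3In2Br3 [In powder, allyl bromide, DMF/THF, rt], −40 → 0 °C; aq NH4Cl; silica chromatography
Reagents that add atoms: allyl bromide, C=CCBr
Why: Periodate oxidation gives the ortho-quinone, and Barbier-type carbonyl allylation by allylindium through a six-membered transition state should take the C5 carbonyl (the C6 carbonyl is deactivated as a vinylogous ester of O1); the new C5 centre forms on a flat dienone remote from C2 and C3 with little facial bias (roughly 1:1 expected), so the (5R) epimer, allyl cis to the C2 aryl group, is isolated by chromatography from its (5S) epimer.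

**Step 13**
Reactants: 17 the tertiary ortho-quinol
Product: 18 (2S,3S,5R)-5-allyl-5-methoxy-3-methyl-2-(3,4,5-trimethoxyphenyl)-2,3-dihydro-1-benzofuran-6(5H)-one
Conditions: MeI (excess), Ag2O, 4 Å MS, MeCN, rt → 40 °C, dark
Reagents that add atoms: iodomethane, CI
Why: Purdie O-methylation alkylates the acidic tertiary α-ketol hydroxyl without forming a free alkoxide, so neither an α-ketol shift nor an anionic oxy-Cope migration of the allyl group can disturb C5.

**Compound list**
1 | 3,4-dihydroxyphenylacetic acid | OC(=O)Cc1ccc(O)c(O)c1 | starting material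
2 | benzyl [3,4-bis(benzyloxy)phenyl]acetate | O=C(Cc1ccc(OCc2ccccc2)c(OCc2ccccc2)c1)OCc1ccccc1 | intermediate
3 | [3,4-bis(benzyloxy)phenyl]acetic acid | OC(=O)Cc1ccc(OCc2ccccc2)c(OCc2ccccc2)c1 | intermediate
4 | [4,5-bis(benzyloxy)-2-bromophenyl]acetic acid | OC(=O)Cc1cc(OCc2ccccc2)c(OCc2ccccc2)cc1Br | intermediate
5 | [4,5-bis(benzyloxy)-2-bromophenyl]acetyl chloride | ClC(=O)Cc1cc(OCc2ccccc2)c(OCc2ccccc2)cc1Br | intermediate
6 | (S)-4-benzyl-1,3-oxazolidin-2-one | O=C1OC[C@H](Cc2ccccc2)N1 | starting material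
7 | (S)-4-benzyl-3-{[4,5-bis(benzyloxy)-2-bromophenyl]acetyl}-1,3-oxazolidin-2-one | O=C1OC[C@H](Cc2ccccc2)N1C(=O)Cc1cc(OCc2ccccc2)c(OCc2ccccc2)cc1Br | intermediate
8 | 3,4,5-trimethoxybenzaldehyde | COc1cc(C=O)cc(OC)c1OC | starting material
9 | Z-dibutylboron enolate of 7 (O–B cis to the aryl group) | CCCCB(CCCC)O/C(=C\c1cc(OCc2ccccc2)c(OCc2ccccc2)cc1Br)N1C(=O)OC[C@@H]1Cc1ccccc1 | intermediate
10 | (4S)-4-benzyl-3-[(2S,3S)-2-[4,5-bis(benzyloxy)-2-bromophenyl]-3-hydroxy-3-(3,4,5-trimethoxyphenyl)propanoyl]-1,3-oxazolidin-2-one | O=C1OC[C@H](Cc2ccccc2)N1C(=O)[C@@H](c1cc(OCc2ccccc2)c(OCc2ccccc2)cc1Br)[C@H](O)c1cc(OC)c(OC)c(OC)c1 | intermediate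
11 | (1S,2R)-2-[4,5-bis(benzyloxy)-2-bromophenyl]-1-(3,4,5-trimethoxyphenyl)propane-1,3-diol | OC[C@@H](c1cc(OCc2ccccc2)c(OCc2ccccc2)cc1Br)[C@H](O)c1cc(OC)c(OC)c(OC)c1 | intermediate
12 | (2R,3S)-2-[4,5-bis(benzyloxy)-2-bromophenyl]-3-hydroxy-3-(3,4,5-trimethoxyphenyl)propyl 4-methylbenzenesulfonate | Cc1ccc(cc1)S(=O)(=O)OC[C@@H](c1cc(OCc2ccccc2)c(OCc2ccccc2)cc1Br)[C@H](O)c1cc(OC)c(OC)c(OC)c1 | intermediate
13 | (1S,2S)-2-[4,5-bis(benzyloxy)-2-bromophenyl]-1-(3,4,5-trimethoxyphenyl)propan-1-ol | C[C@@H](c1cc(OCc2ccccc2)c(OCc2ccccc2)cc1Br)[C@H](O)c1cc(OC)c(OC)c(OC)c1 | intermediate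
14 | (2S,3S)-5,6-bis(benzyloxy)-3-methyl-2-(3,4,5-trimethoxyphenyl)-2,3-dihydro-1-benzofuran (trans) | C[C@@H]1[C@@H](c2cc(OC)c(OC)c(OC)c2)Oc2cc(OCc3ccccc3)c(OCc3ccccc3)cc12 | intermediate
15 | (2S,3S)-3-methyl-2-(3,4,5-trimethoxyphenyl)-2,3-dihydro-1-benzofuran-5,6-diol | C[C@@H]1[C@@H](c2cc(OC)c(OC)c(OC)c2)Oc2cc(O)c(O)cc12 | intermediate
16 | (2S,3S)-3-methyl-2-(3,4,5-trimethoxyphenyl)-2,3-dihydro-1-benzofuran-5,6-dione (ortho-quinone) | C[C@@H]1[C@@H](c2cc(OC)c(OC)c(OC)c2)OC2=CC(=O)C(=O)C=C12 | intermediate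
17 | (2S,3S,5R)-5-allyl-5-hydroxy-3-methyl-2-(3,4,5-trimethoxyphenyl)-2,3-dihydro-1-benzofuran-6(5H)-one | C=CC[C@@]1(O)C=C2C(=CC1=O)O[C@H](c1cc(OC)c(OC)c(OC)c1)[C@H]2C | intermediate
18 | (2S,3S,5R)-5-allyl-5-methoxy-3-methyl-2-(3,4,5-trimethoxyphenyl)-2,3-dihydro-1-benzofuran-6(5H)-one | C=CC[C@@]1(OC)C=C2C(=CC1=O)O[C@H](c1cc(OC)c(OC)c(OC)c1)[C@H]2C | target

**Totals**
Total steps: 13. Longest linear sequence: 13 (1 → 18); 6 and 8 enter as bought fragments.

**Steps most likely to fail, with fallbacks**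

Step 12 (quinone generation and allylation). The free ortho-quinone is labile, two carbonyls compete, and C5 forms without facial control. The fallback is a masked-quinone route that sets out from 15 and comes back at 18, and it also bypasses step 13. Mono-O-methylation of the more acidic 6-hydroxyl of 15 (Li2CO3, MeI, DMF; regioisomer removed on silica) gives (2S,3S)-6-methoxy-3-methyl-2-(3,4,5-trimethoxyphenyl)-2,3-dihydro-1-benzofuran-5-ol F1. PhI(OAc)2 in MeOH at 0 °C dearomatises it para to the phenol to the quinone monoketal (2S,3S)-6,7a-dimethoxy-3-methyl-2-(3,4,5-trimethoxyphenyl)-3,7a-dihydro-1-benzofuran-5(2H)-one F2 (C7a epimers, both serve). Allylmagnesium bromide (C3H5MgBr, THF, −78 °C) adds 1,2 to its only carbonyl to give the tertiary alcohol (2S,3S)-5-allyl-6,7a-dimethoxy-3-methyl-2-(3,4,5-trimethoxyphenyl)-2,3,5,7a-tetrahydro-1-benzofuran-5-ol F3. NaH/MeI converts this into (2S,3S)-5-allyl-5,6,7a-trimethoxy-3-methyl-2-(3,4,5-trimethoxyphenyl)-2,3,5,7a-tetrahydro-1-benzofuran F4. Dilute aqueous oxalic acid in THF then hydrolyses the vinylogous orthoester, with loss of two methanol, to the cyclic vinylogous ester 18 and its C5 epimer, which are separated by chromatography.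

Step 13 (O-methylation of a hindered tertiary α-ketol). The fallback is a sigmatropic detour that sets out from 17 and comes back at 18. KH with 18-crown-6 in THF (−20 → 0 °C) triggers a suprafacial anionic oxy-Cope shift of the allyl group from C5 to C3a. Aqueous quench gives the enolised diketone (2S,3S,3aS)-3a-allyl-5-hydroxy-3-methyl-2-(3,4,5-trimethoxyphenyl)-3,3a-dihydro-1-benzofuran-6(2H)-one F5. Its acidic enol is methylated easily (Me2SO4, K2CO3, acetone) to (2S,3S,3aS)-3a-allyl-5-methoxy-3-methyl-2-(3,4,5-trimethoxyphenyl)-3,3a-dihydro-1-benzofuran-6(2H)-one F6. Warming this in toluene (about 100–110 °C, monitored and stopped before any aryl allyl ether appears) returns the allyl group suprafacially to C5 by a Cope rearrangement, giving 18 with the original (5R) configuration.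

Step 10 (copper-catalysed ring closure on an electron-rich aryl bromide). The fallback is an acid-mediated closure from the phenol that sets out from 13 and comes back at 14. n-BuLi (2.2 equiv, THF, −78 °C; alkoxide formation, then bromine–lithium exchange) and B(OMe)3 give, after hydrolysis, {4,5-bis(benzyloxy)-2-[(1S,2S)-1-hydroxy-1-(3,4,5-trimethoxyphenyl)propan-2-yl]phenyl}boronic acid F7. This is oxidised in the same flask (H2O2, NaOH) to the phenol (1S,2S)-2-[4,5-bis(benzyloxy)-2-hydroxyphenyl]-1-(3,4,5-trimethoxyphenyl)propan-1-ol F8. Catalytic TsOH in CH2Cl2 ionises the electron-rich benzylic alcohol and the phenol traps the cation to give the thermodynamically preferred trans ring, 14 (C3 is untouched and C2 is set trans to it).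

**Further compounds**
F1 | step 12 | (2S,3S)-6-methoxy-3-methyl-2-(3,4,5-trimethoxyphenyl)-2,3-dihydro-1-benzofuran-5-ol | C[C@@H]1[C@@H](c2cc(OC)c(OC)c(OC)c2)Oc2cc(OC)c(O)cc12
F2 | step 12 | (2S,3S)-6,7a-dimethoxy-3-methyl-2-(3,4,5-trimethoxyphenyl)-3,7a-dihydro-1-benzofuran-5(2H)-one, C7a epimers | C[C@@H]1[C@@H](c2cc(OC)c(OC)c(OC)c2)OC2(OC)C=C(OC)C(=O)C=C12
F3 | step 12 | (2S,3S)-5-allyl-6,7a-dimethoxy-3-methyl-2-(3,4,5-trimethoxyphenyl)-2,3,5,7a-tetrahydro-1-benzofuran-5-ol, C5 and C7a epimers | C=CCC1(O)C=C2[C@H](C)[C@@H](c3cc(OC)c(OC)c(OC)c3)OC2(OC)C=C1OC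
F4 | step 12 | (2S,3S)-5-allyl-5,6,7a-trimethoxy-3-methyl-2-(3,4,5-trimethoxyphenyl)-2,3,5,7a-tetrahydro-1-benzofuran, C5 and C7a epimers | C=CCC1(OC)C=C2[C@H](C)[C@@H](c3cc(OC)c(OC)c(OC)c3)OC2(OC)C=C1OC
F5 | step 13 | (2S,3S,3aS)-3a-allyl-5-hydroxy-3-methyl-2-(3,4,5-trimethoxyphenyl)-3,3a-dihydro-1-benzofuran-6(2H)-one | C=CC[C@]12C=C(O)C(=O)C=C1O[C@H](c1cc(OC)c(OC)c(OC)c1)[C@H]2C
F6 | step 13 | (2S,3S,3aS)-3a-allyl-5-methoxy-3-methyl-2-(3,4,5-trimethoxyphenyl)-3,3a-dihydro-1-benzofuran-6(2H)-one | C=CC[C@]12C=C(OC)C(=O)C=C1O[C@H](c1cc(OC)c(OC)c(OC)c1)[C@H]2C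
F7 | step 10 | {4,5-bis(benzyloxy)-2-[(1S,2S)-1-hydroxy-1-(3,4,5-trimethoxyphenyl)propan-2-yl]phenyl}boronic acid | C[C@@H](c1cc(OCc2ccccc2)c(OCc2ccccc2)cc1B(O)O)[C@H](O)c1cc(OC)c(OC)c(OC)c1
F8 | step 10 | (1S,2S)-2-[4,5-bis(benzyloxy)-2-hydroxyphenyl]-1-(3,4,5-trimethoxyphenyl)propan-1-ol | C[C@@H](c1cc(OCc2ccccc2)c(OCc2ccccc2)cc1O)[C@H](O)c1cc(OC)c(OC)c(OC)c1
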